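(The numbers are those of an exercise; the flask was simulated.)

Take the flask by the fraction of substrate left, not the fraction made.

substrate 0.12 M; partner 0.700 equiv; free catalyst 0.5 mol%; time 5.0 min
    catalyst intermediate A + catalyst intermediate A ⇌ resting dimer (K1 = 780 /M, k1 = 185 /M/s)
    substrate + free catalyst ⇌ catalyst intermediate A (K2 = 2.98 /M, k2 = 244 /M/s)
    partner + catalyst intermediate B ⇌ catalyst intermediate C (K3 = 10.7 /M, k3 = 78.0 /M/s)
    catalyst intermediate C ⇌ free catalyst + product (K4 = 0.0426 M, k4 = 38.8 /s)
    catalyst intermediate A ⇌ catalyst intermediate B (K5 = 19, k5 = 1720 /s)
- percent here means substrate units held: one resting dimer counts as two
- where a step has two of a species, its rate is k times that concentration squared, and two are used at each turn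
- run time (flask): 5.0 min
* share of the substrate used up at 5.0 min
* product at 5.0 min, in percent of the substrate charged

Once round, the catalyst comes back and substrate + partner ⇌ product remains, so the four equilibrium constants of the round multiply. Their multiple times the [substrate] charged is the equilibrium number, 3.10. At rest, it equals product divided by substrate left times partner left, each as a fraction of the substrate charged.

Call the substrate fraction left f. Product is then what f lacks of the whole, and partner left is f minus 0.300. Solving gives f = 55.7%, so this reckoning commits to 44.3% product. That is less than the 70.0% that partner, the limiting reagent, allows, and 36.7% of the partner stays unused.

One number serves if the flask arrives in time and the catalyst holds little. The forward half-life of substrate through its binding step, 0.079 min with concentrations held at their charge, is shorter than 5.0 min, though that is one step's forward rate and not the whole round. A catalyst in a bound form holds one substrate unit, so the gap between conversion and yield is of the size of the loading of 0.5 mol%.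

The forecast gives 44.5% conversion and 44.1% product, a product figure lower than this reckoning's, holding that “the flask should reach the overall equilibrium”. The simulation gives 44.6% and 44.2%, so the forecast stands within the tolerance.

In the flask, the same quotient reads 1.04 at 0.500 min and 3.10 at 5.00 min, beside an equilibrium number of 3.10. For the neighbour flask with 1.80 equiv of partner, the same number reckons 76.3% product, and that flask gives 76.0%. With partner at 0.602 equiv or 0.808 equiv, conversion stands 5 points from that of the recipe flask. The slowest mode of the recipe flask as it stands at 5.00 min has a half-life of 0.353 min, and at 50.0 min that flask reads 44.6% conversion and 44.2% product, no change from 5.0 min.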